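In a one-step world the substrate would lose a fixed fraction of itself each minute from the first moment, and a percent yield would simply count minutes; here no gas is in solution at the start, so we expect the count to begin late.

| setting | eta | gamma | flask |
|---|---|---|---|
| substrate | 0.25 M | 0.17 M | 0.25 M |
| gas phase | 15 mM (held) | 15 mM (held) | 15 mM (held) |
| remark | the very flask that is asked about, followed so far | run made earlier |  |
| time |  |  | 80 min |

| eta: time / min | eta: target / % | gamma: time / min | gamma: target / % |
|---|---|---|---|
| 3.00 | 0 | 4.00 | 0 |
| 5.00 | 0.4 | 10.0 | 0.1 |
| 8.00 | 0.6 | 20.0 | 1.2 |
| 15.0 | 0.4 | 30.0 | 2.2 |
| 25.0 | 1.7 | 40.0 | 3.1 |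
| 40.0 | 2.9 | 60.0 | 5.3 |

(scatter of a reading: 0.3 percentage points)

1. target at 80 min, in percent of the substrate charged
2. concentration of dissolved gas in solution at 80 min, in percent of saturation

- at the start none of the gas phase is in solution

Run gamma looks nearly the same as the eta flask, with less substrate and the same gas. At 40.0 min the two read 3.1% and 2.9%, apart by 0.2 percentage points with a scatter of 0.3 points on each, so the percent yield shows no sign of the charge, as in a pseudo-first-order step. Their last readings do differ, gamma's being the higher, but gamma was also read later, so we take the clock as the difference between them. From 20.0 min to 60.0 min the gamma readings give a turnover rate of 0.00102 min⁻¹, the fraction of the substrate becoming target each minute along that stretch of the run, and the line through those two readings starts at a lag of 8.29 min. Rate times the minutes past the lag counts the turnovers, and the yield is one minus the exponential of minus that count. For the eta flask at 80 min we count 0.0735, which gives 7.09%. The forecast differs from this reckoning, with 6.3% (5.5% to 7.3%) of target and dissolved gas at 85% of saturation (70% to 96%), on the view of “a reaction that waits for the gas to dissolve”.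

    substrate → side product (k = 9.90 × 10⁻⁵ min⁻¹)
    substrate + dissolved gas → target (k = 0.0910 M⁻¹ min⁻¹)
    gas phase ⇌ dissolved gas, rate k3*(csat - [dissolved gas]) (kL = 0.0680 min⁻¹)

The flask gives 6.83% of target, inside the forecast's range and a little under our 7.09%, while its dissolved gas stands at 76.1% of saturation, lower than the forecast's 85%. The target stands at 6.83% because the flask has had little time: our count for it is 0.0735, and the same flask left ten times as long holds 56.7%. The turnover rate carries to the neighbour flask left until 5.0 h, where 0.299 turnovers give 25.8% against the 26.0% of target it holds.

The earlier runs and the new flask were computed on assumed constants; noise was put on by code.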